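**Assumption:** the target SMILES has no stereocentre and fixes no biaryl axis, so there is no enantiomer to select; the compound is made as the constitution drawn. Compounds 1, 2 and 7 are purchased.

## Retrosynthetic overview

1. The target is a biflavone: an apigenin-type flavone (unit A) joined through C3′ of its B ring to C8 of a chrysoeriol-type flavone (unit B). The last operation removes six benzyl ethers; the single OMe comes from vanillin.
2. Key disconnection: the C3′(unit A)–C8(unit B) biaryl bond, by Suzuki–Miyaura coupling of an 8-iodoflavone (unit B) with a flavone 3′-pinacol boronate (unit A).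
3. Each flavone comes from one common 2-hydroxy-4,6-bis(benzyloxy)acetophenone plus a benzaldehyde: Claisen–Schmidt chalcone, then I2/DMSO oxidative cyclisation. Iodine goes onto C8 of unit B after ring closure; bromine (the boron precursor) comes in with the aldehyde of unit A.
4. Ring order: the pyranone rings of unit B and unit A are closed in parallel, then the biaryl bond is made; no ring is formed after the coupling.

## Route

**Step 1**
Reactants: 1 1-[2,4-bis(benzyloxy)-6-hydroxyphenyl]ethan-1-one; 2 4-(benzyloxy)-3-methoxybenzaldehyde (O-benzylvanillin)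
Product: 3 (E)-1-[2,4-bis(benzyloxy)-6-hydroxyphenyl]-3-[4-(benzyloxy)-3-methoxyphenyl]prop-2-en-1-one
Conditions: KOH (50% aq., 10 equiv), EtOH/THF, rt, 48 h; then 1 M HCl to pH 5
Reagents that add atoms: none
Why: Claisen–Schmidt condensation; the enolate of the methyl ketone adds to the non-enolisable aldehyde and E1cB loss of water gives the conjugated E-enone, leaving the chelated phenol free for ring closure.

**Step 2**
Reactants: 3 (E)-1-[2,4-bis(benzyloxy)-6-hydroxyphenyl]-3-[4-(benzyloxy)-3-methoxyphenyl]prop-2-en-1-one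
Product: 5 5,7-bis(benzyloxy)-2-[4-(benzyloxy)-3-methoxyphenyl]-4H-chromen-4-one, via racemic flavanone 4 (not isolated)
Conditions: I2 (10 mol %), DMSO, 130 °C, 4 h
Reagents that add atoms: none
Why: Iodine-catalysed oxidative cyclisation; oxa-Michael addition of the phenol gives flavanone 4, α-iodination and loss of hydrogen iodide give the flavone while DMSO re-oxidises hydrogen iodide to I2, so the transient racemic C2 centre is erased.

**Step 3**
Reactants: 5 5,7-bis(benzyloxy)-2-[4-(benzyloxy)-3-methoxyphenyl]-4H-chromen-4-one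
Product: 6 5,7-bis(benzyloxy)-2-[4-(benzyloxy)-3-methoxyphenyl]-8-iodo-4H-chromen-4-one
Conditions: NIS (1.05 equiv), TFA (0.2 equiv), CH2Cl2/MeCN, 0 °C to rt, dark
Reagents that add atoms: N-iodosuccinimide (NIS), O=C1CCC(=O)N1I
Why: Electrophilic aromatic iodination; ring A is the most electron-rich ring and, with the 5-oxygen alkylated, attack should go to C8 (ortho to the ring oxygen and 7-OBn, para to 5-OBn) because C6 is shielded between two benzyloxy groups.

**Step 4**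
Reactants: 1 1-[2,4-bis(benzyloxy)-6-hydroxyphenyl]ethan-1-one; 7 4-(benzyloxy)-3-bromobenzaldehyde
Product: 8 (E)-1-[2,4-bis(benzyloxy)-6-hydroxyphenyl]-3-[4-(benzyloxy)-3-bromophenyl]prop-2-en-1-one
Conditions: KOH (50% aq., 10 equiv), EtOH/THF, rt, 48 h; then 1 M HCl to pH 5
Reagents that add atoms: none
Why: Claisen–Schmidt condensation as in step 1; the aryl bromide is inert to aqueous KOH at room temperature.

**Step 5**
Reactants: 8 (E)-1-[2,4-bis(benzyloxy)-6-hydroxyphenyl]-3-[4-(benzyloxy)-3-bromophenyl]prop-2-en-1-one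
Product: 10 5,7-bis(benzyloxy)-2-[4-(benzyloxy)-3-bromophenyl]-4H-chromen-4-one, via racemic bromoflavanone 9 (not isolated)
Conditions: I2 (10 mol %), DMSO, 130 °C, 4 h
Reagents that add atoms: none
Why: The same iodine-catalysed oxidative cyclisation (oxa-Michael, α-iodination, elimination); the aryl bromide and benzyl ethers are spectators and the racemic C2 centre of 9 is erased.

**Step 6**
Reactants: 10 5,7-bis(benzyloxy)-2-[4-(benzyloxy)-3-bromophenyl]-4H-chromen-4-one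
Product: 11 5,7-bis(benzyloxy)-2-[4-(benzyloxy)-3-(4,4,5,5-tetramethyl-1,3,2-dioxaborolan-2-yl)phenyl]-4H-chromen-4-one
Conditions: B2pin2 (1.5 equiv), PdCl2(dppf)·CH2Cl2 (5 mol %), KOAc (3 equiv), 1,4-dioxane, 90 °C, Ar
Reagents that add atoms: bis(pinacolato)diboron (B2pin2), CC1(C)OB(OC1(C)C)B1OC(C)(C)C(C)(C)O1
Why: Miyaura borylation; zerovalent palladium inserts into the aryl–bromine bond, acetate-assisted transmetalation with B2pin2 and reductive elimination give the aryl boronate, and KOAc is too weak a base to drive homocoupling.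

**Step 7**
Reactants: 6 5,7-bis(benzyloxy)-2-[4-(benzyloxy)-3-methoxyphenyl]-8-iodo-4H-chromen-4-one; 11 5,7-bis(benzyloxy)-2-[4-(benzyloxy)-3-(4,4,5,5-tetramethyl-1,3,2-dioxaborolan-2-yl)phenyl]-4H-chromen-4-one (1.3 equiv)
Product: 12 5,7-bis(benzyloxy)-8-{2-(benzyloxy)-5-[5,7-bis(benzyloxy)-4-oxo-4H-chromen-2-yl]phenyl}-2-[4-(benzyloxy)-3-methoxyphenyl]-4H-chromen-4-one
Conditions: Pd(OAc)2 (5 mol %), SPhos (10 mol %), K3PO4 (3 equiv), 1,4-dioxane/H2O (5:1), 90 °C, Ar
Reagents that add atoms: none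
Why: Suzuki–Miyaura cross-coupling; the bulky electron-rich SPhos ligand lets zerovalent palladium insert into the hindered carbon–iodine bond of 6 and couple boronate 11 to the tri-ortho-substituted biaryl, whose axis is not a defined stereo element.

**Step 8**
Reactants: 12 5,7-bis(benzyloxy)-8-{2-(benzyloxy)-5-[5,7-bis(benzyloxy)-4-oxo-4H-chromen-2-yl]phenyl}-2-[4-(benzyloxy)-3-methoxyphenyl]-4H-chromen-4-one
Product: 13 8-[5-(5,7-dihydroxy-4-oxo-4H-chromen-2-yl)-2-hydroxyphenyl]-5,7-dihydroxy-2-(4-hydroxy-3-methoxyphenyl)-4H-chromen-4-one (target)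
Conditions: H2 (1 atm), 10% Pd/C, THF/MeOH (1:1), rt
Reagents that add atoms: none
Why: Catalytic hydrogenolysis cleaves the six benzylic C–O bonds; the aryl methyl ether has no benzylic C–O bond and the vinylogous-ester C2=C3 bonds of flavones resist hydrogenation at 1 atm and room temperature.

## Compound list

1 | 1-[2,4-bis(benzyloxy)-6-hydroxyphenyl]ethan-1-one | CC(=O)c1c(O)cc(OCc2ccccc2)cc1OCc1ccccc1 | starting material
2 | 4-(benzyloxy)-3-methoxybenzaldehyde | COc1cc(C=O)ccc1OCc1ccccc1 | starting material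
3 | (E)-1-[2,4-bis(benzyloxy)-6-hydroxyphenyl]-3-[4-(benzyloxy)-3-methoxyphenyl]prop-2-en-1-one | COc1cc(/C=C/C(=O)c2c(O)cc(OCc3ccccc3)cc2OCc2ccccc2)ccc1OCc1ccccc1 | intermediate
4 | 5,7-bis(benzyloxy)-2-[4-(benzyloxy)-3-methoxyphenyl]-2,3-dihydro-4H-chromen-4-one (racemic at C2, not isolated) | COc1cc(C2CC(=O)c3c(OCc4ccccc4)cc(OCc4ccccc4)cc3O2)ccc1OCc1ccccc1 | intermediate
5 | 5,7-bis(benzyloxy)-2-[4-(benzyloxy)-3-methoxyphenyl]-4H-chromen-4-one | COc1cc(-c2cc(=O)c3c(OCc4ccccc4)cc(OCc4ccccc4)cc3o2)ccc1OCc1ccccc1 | intermediate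
6 | 5,7-bis(benzyloxy)-2-[4-(benzyloxy)-3-methoxyphenyl]-8-iodo-4H-chromen-4-one | COc1cc(-c2cc(=O)c3c(OCc4ccccc4)cc(OCc4ccccc4)c(I)c3o2)ccc1OCc1ccccc1 | intermediate
7 | 4-(benzyloxy)-3-bromobenzaldehyde | O=Cc1ccc(OCc2ccccc2)c(Br)c1 | starting material
8 | (E)-1-[2,4-bis(benzyloxy)-6-hydroxyphenyl]-3-[4-(benzyloxy)-3-bromophenyl]prop-2-en-1-one | O=C(/C=C/c1ccc(OCc2ccccc2)c(Br)c1)c1c(O)cc(OCc2ccccc2)cc1OCc1ccccc1 | intermediate
9 | 5,7-bis(benzyloxy)-2-[4-(benzyloxy)-3-bromophenyl]-2,3-dihydro-4H-chromen-4-one (racemic at C2, not isolated) | O=C1CC(c2ccc(OCc3ccccc3)c(Br)c2)Oc2cc(OCc3ccccc3)cc(OCc3ccccc3)c21 | intermediate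
10 | 5,7-bis(benzyloxy)-2-[4-(benzyloxy)-3-bromophenyl]-4H-chromen-4-one | O=c1cc(-c2ccc(OCc3ccccc3)c(Br)c2)oc2cc(OCc3ccccc3)cc(OCc3ccccc3)c12 | intermediate
11 | 5,7-bis(benzyloxy)-2-[4-(benzyloxy)-3-(4,4,5,5-tetramethyl-1,3,2-dioxaborolan-2-yl)phenyl]-4H-chromen-4-one | O=c1cc(-c2ccc(OCc3ccccc3)c(B3OC(C)(C)C(C)(C)O3)c2)oc2cc(OCc3ccccc3)cc(OCc3ccccc3)c12 | intermediate
12 | 5,7-bis(benzyloxy)-8-{2-(benzyloxy)-5-[5,7-bis(benzyloxy)-4-oxo-4H-chromen-2-yl]phenyl}-2-[4-(benzyloxy)-3-methoxyphenyl]-4H-chromen-4-one | COc1cc(-c2cc(=O)c3c(OCc4ccccc4)cc(OCc4ccccc4)c(-c4cc(-c5cc(=O)c6c(OCc7ccccc7)cc(OCc7ccccc7)cc6o5)ccc4OCc4ccccc4)c3o2)ccc1OCc1ccccc1 | intermediate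
13 | 8-[5-(5,7-dihydroxy-4-oxo-4H-chromen-2-yl)-2-hydroxyphenyl]-5,7-dihydroxy-2-(4-hydroxy-3-methoxyphenyl)-4H-chromen-4-one | COc1cc(-c2cc(=O)c3c(O)cc(O)c(-c4cc(-c5cc(=O)c6c(O)cc(O)cc6o5)ccc4O)c3o2)ccc1O | target

## Totals

Total step count: 8.
Longest linear sequence: 5 steps (steps 1, 2, 3, 7, 8 or, equally, steps 4, 5, 6, 7, 8).

## Three steps most likely to fail, each with a fallback

**Step 3 (C8 against C6 iodination, over-iodination).** If NIS gives the 6-iodo isomer or a mixture, the halogen is put in before the pyranone ring exists, so that ring closure fixes its position. The fallback sets out from compound 1 and comes back at compound 6. Compound 1 is iodinated with NIS (DMF, 0 °C to rt) ortho to its free chelated phenol to give 1-[4,6-bis(benzyloxy)-2-hydroxy-3-iodophenyl]ethan-1-one F1. Claisen–Schmidt condensation of this ketone with aldehyde 2 (KOH, EtOH/THF, rt) gives (E)-1-[4,6-bis(benzyloxy)-2-hydroxy-3-iodophenyl]-3-[4-(benzyloxy)-3-methoxyphenyl]prop-2-en-1-one F2. I2/DMSO at 110–120 °C then closes the ring through the only free hydroxyl by way of racemic 5,7-bis(benzyloxy)-2-[4-(benzyloxy)-3-methoxyphenyl]-8-iodo-2,3-dihydro-4H-chromen-4-one F3 (not isolated), so the iodine can only end up at C8 of 6.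

**Step 7 (tri-ortho-substituted biaryl from two bulky flavones, protodeboronation of 11).** If the coupling of the two flavones fails, the biaryl bond is made with a small boronate and the pyranone ring of unit A is built afterwards. The fallback sets out from compound 7 and comes back at compound 12; compounds 8 to 11 are then not needed. Miyaura borylation of 7 (B2pin2, PdCl2(dppf)·CH2Cl2, KOAc, 1,4-dioxane, 80 °C) gives 4-(benzyloxy)-3-(4,4,5,5-tetramethyl-1,3,2-dioxaborolan-2-yl)benzaldehyde F4. Used in two- to threefold excess, it is coupled with iodide 6 (Pd(OAc)2, SPhos, K3PO4, 1,4-dioxane/H2O, 90 °C) to give 4-(benzyloxy)-3-{5,7-bis(benzyloxy)-2-[4-(benzyloxy)-3-methoxyphenyl]-4-oxo-4H-chromen-8-yl}benzaldehyde F5. Claisen–Schmidt condensation of this aldehyde with ketone 1 (KOH, EtOH/THF, rt) gives 5,7-bis(benzyloxy)-8-{2-(benzyloxy)-5-[(E)-3-[2,4-bis(benzyloxy)-6-hydroxyphenyl]-3-oxoprop-1-en-1-yl]phenyl}-2-[4-(benzyloxy)-3-methoxyphenyl]-4H-chromen-4-one F6. I2/DMSO at 130 °C converts it, by way of 5,7-bis(benzyloxy)-8-{2-(benzyloxy)-5-[5,7-bis(benzyloxy)-4-oxo-3,4-dihydro-2H-chromen-2-yl]phenyl}-2-[4-(benzyloxy)-3-methoxyphenyl]-4H-chromen-4-one F7 (racemic at the flavanone C2, not isolated), into 12.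

**Step 8 (sixfold hydrogenolysis; stalling on poorly soluble, partly debenzylated material or saturation of C2=C3).** If hydrogen gives incomplete cleavage or flavanone by-products, the reductive cleavage is replaced by Lewis-acid dealkylation. The fallback sets out from compound 12 and comes back at compound 13. BCl3 (12 equiv) with pentamethylbenzene (18 equiv) as benzyl-cation trap in CH2Cl2 at −78 °C to 0 °C, then MeOH/H2O quench, cleaves all six aryl benzyl ethers. No C=C reduction is possible, and the aryl methyl ether, which is not peri to a carbonyl, is not attacked at this temperature. This fallback makes no new compound F0.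

## Further compounds

F1 | step 3 | 1-[4,6-bis(benzyloxy)-2-hydroxy-3-iodophenyl]ethan-1-one | CC(=O)c1c(O)c(I)c(OCc2ccccc2)cc1OCc1ccccc1
F2 | step 3 | (E)-1-[4,6-bis(benzyloxy)-2-hydroxy-3-iodophenyl]-3-[4-(benzyloxy)-3-methoxyphenyl]prop-2-en-1-one | COc1cc(/C=C/C(=O)c2c(O)c(I)c(OCc3ccccc3)cc2OCc2ccccc2)ccc1OCc1ccccc1
F3 | step 3 | 5,7-bis(benzyloxy)-2-[4-(benzyloxy)-3-methoxyphenyl]-8-iodo-2,3-dihydro-4H-chromen-4-one (racemic at C2) | COc1cc(C2CC(=O)c3c(OCc4ccccc4)cc(OCc4ccccc4)c(I)c3O2)ccc1OCc1ccccc1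
F4 | step 7 | 4-(benzyloxy)-3-(4,4,5,5-tetramethyl-1,3,2-dioxaborolan-2-yl)benzaldehyde | O=Cc1ccc(OCc2ccccc2)c(B2OC(C)(C)C(C)(C)O2)c1
F5 | step 7 | 4-(benzyloxy)-3-{5,7-bis(benzyloxy)-2-[4-(benzyloxy)-3-methoxyphenyl]-4-oxo-4H-chromen-8-yl}benzaldehyde | COc1cc(-c2cc(=O)c3c(OCc4ccccc4)cc(OCc4ccccc4)c(-c4cc(C=O)ccc4OCc4ccccc4)c3o2)ccc1OCc1ccccc1
F6 | step 7 | 5,7-bis(benzyloxy)-8-{2-(benzyloxy)-5-[(E)-3-[2,4-bis(benzyloxy)-6-hydroxyphenyl]-3-oxoprop-1-en-1-yl]phenyl}-2-[4-(benzyloxy)-3-methoxyphenyl]-4H-chromen-4-one | COc1cc(-c2cc(=O)c3c(OCc4ccccc4)cc(OCc4ccccc4)c(-c4cc(/C=C/C(=O)c5c(O)cc(OCc6ccccc6)cc5OCc5ccccc5)ccc4OCc4ccccc4)c3o2)ccc1OCc1ccccc1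
F7 | step 7 | 5,7-bis(benzyloxy)-8-{2-(benzyloxy)-5-[5,7-bis(benzyloxy)-4-oxo-3,4-dihydro-2H-chromen-2-yl]phenyl}-2-[4-(benzyloxy)-3-methoxyphenyl]-4H-chromen-4-one (racemic at the flavanone C2) | COc1cc(-c2cc(=O)c3c(OCc4ccccc4)cc(OCc4ccccc4)c(-c4cc(C5CC(=O)c6c(OCc7ccccc7)cc(OCc7ccccc7)cc6O5)ccc4OCc4ccccc4)c3o2)ccc1OCc1ccccc1
F0 | step 8 | none | none
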